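**Retrosynthetic overview**

1. The target is reached by two late, hydroxyl-steered epoxidations of a (1(10)Z,4Z)-germacra-1(10),4,11-triene-3,8,9-triol core: peracid from the free O3 for the 4,5-oxirane, then VO(acac)2/t-BuOOH from the free O9 for the 1,10-oxirane. Each ester goes on as its hydroxyl is released.
2. Key disconnection C8–C9: the ten-membered ring is closed by adding a γ-alkoxyallylchromium to the C8 aldehyde. The reagent comes from the C9 enal acetal, so the former carbonyl carbon acts as the nucleophile (an α-oxyallyl anion, i.e. an acyl anion one oxidation level down). This step is meant to set C8, C9 and the Z C1=C10 olefin together.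
3. The open-chain precursor gets C9/C10 by cross-metathesis with methacrolein and C1–C3 by asymmetric allylboration of a Z-enal (sets C3).
4. C3–C8, with the Z C4=C5 olefin and C7, come from (S)-carvone by α′-hydroxylation, reduction and glycol cleavage of the C3–C8 bond.
5. Ring order: carvone six-membered ring opened, then ten-membered carbocycle (key step), then 4,5-oxirane, then 1,10-oxirane.

Assumption: ring positions use germacrane numbering (C1=C10(CH3), C3–O, C4(CH3)=C5, C7 isopropenyl, C8–O, C9–O), and (4-methoxybenzyloxy)trimethylsilane is taken as a purchasable reagent.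

**Route**

Step 1
Reactants: 1 (S)-(+)-carvone
Product: 3 (5R,6R)-6-hydroxycarvone, via lithium dienolate 2 (not isolated)
Conditions: LiN(iPr)2 (LDA), THF, −78 °C; then 2-(phenylsulfonyl)-3-phenyloxaziridine, −78 °C; NH4Cl
Reagents that add atoms: 2-(phenylsulfonyl)-3-phenyloxaziridine, O=S(=O)(c1ccccc1)N1OC1c1ccccc1
Why: Kinetic α′-deprotonation and Davis oxidation of the cross-conjugated enolate give the acyloin, with oxygen entering anti to the isopropenyl group; the new carbinol is only a handle for the later ring cleavage and the carvone stereocentre (future C7) is untouched.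

Step 2
Reactants: 3 (5R,6R)-6-hydroxycarvone
Product: 4 (1R,6R)-3-methyl-6-(prop-1-en-2-yl)cyclohex-3-ene-1,2-diol
Conditions: NaBH4, CeCl3·7H2O, MeOH, −20 °C
Reagents that add atoms: none
Why: Luche 1,2-reduction of the enone gives the vicinal diol; the new carbinol configuration is irrelevant because both carbinol carbons become aldehydes in step 3.

Step 3
Reactants: 4 (1R,6R)-3-methyl-6-(prop-1-en-2-yl)cyclohex-3-ene-1,2-diol
Product: 6 (2Z,5R)-5-(hydroxymethyl)-2,6-dimethylhepta-2,6-dienal, via dialdehyde 5 (not isolated)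
Conditions: NaIO4, THF/pH 7 buffer, 0 °C; crude in EtOH/CH2Cl2 (3:7), NaBH4 (0.3 equiv), −78 °C
Reagents that add atoms: none
Why: Malaprade glycol cleavage opens the ring between the future C3 and C8, so the Z geometry of C4=C5 is inherited from the cyclohexene, and at −78 °C borohydride reduces the unconjugated C8 aldehyde much faster than the hindered conjugated C3 aldehyde (chemoselective aldehyde reduction); C7 is not touched.

Step 4
Reactants: 6 (2Z,5R)-5-(hydroxymethyl)-2,6-dimethylhepta-2,6-dienal; 7 allylboronic acid pinacol ester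
Product: 8 (2R,4Z,6S)-5-methyl-2-(prop-1-en-2-yl)nona-4,8-diene-1,6-diol
Conditions: (S)-TRIP phosphoric acid [(S)-3,3′-bis(2,4,6-triisopropylphenyl)-1,1′-binaphthyl-2,2′-diyl hydrogen phosphate] (5 mol%), 7 (2 equiv), toluene, −30 °C; aq. NaHCO3
Reagents that add atoms: none
Why: Chiral phosphoric acid-catalysed allylboration (Antilla type) under reagent control; the (S)-acid, the antipode of the one recalled as giving (R)-carbinols from aryl and alkenyl aldehydes, should deliver allyl to the Si face of the enal and set C3 as S, with the free primary alcohol carried as a transient borate.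

Step 5
Reactants: 8 (2R,4Z,6S)-5-methyl-2-(prop-1-en-2-yl)nona-4,8-diene-1,6-diol
Product: 9 (4S,5Z,8R)-5,9-dimethyl-4-(triethylsilyloxy)-8-[(triethylsilyloxy)methyl]deca-1,5,9-triene
Conditions: Et3SiCl, imidazole, DMF, 0 °C to rt
Reagents that add atoms: chlorotriethylsilane, CC[Si](CC)(CC)Cl
Why: Standard bis-silylation; the primary and secondary triethylsilyl ethers are told apart later by the oxidation in step 8.

Step 6
Reactants: 9 (4S,5Z,8R)-5,9-dimethyl-4-(triethylsilyloxy)-8-[(triethylsilyloxy)methyl]deca-1,5,9-triene; 10 methacrolein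
Product: 11 (2E,5S,6Z,9R)-2,6,10-trimethyl-5-(triethylsilyloxy)-9-[(triethylsilyloxy)methyl]undeca-2,6,10-trienal
Conditions: Hoveyda–Grubbs second-generation catalyst, RuCl2(H2IMes)(=CH-C6H4-2-OiPr) (5 mol%), 10 (5 equiv), CH2Cl2, 40 °C
Reagents that add atoms: none
Why: Olefin cross-metathesis of the only monosubstituted alkene with methacrolein gives the E-enal, while the isopropenyl and trisubstituted olefins are spectators; the E geometry does not matter because this double bond is transposed in step 9.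

Step 7
Reactants: 11 (2E,5S,6Z,9R)-2,6,10-trimethyl-5-(triethylsilyloxy)-9-[(triethylsilyloxy)methyl]undeca-2,6,10-trienal
Product: 12 (2E,5S,6Z,9R)-1,1-bis(4-methoxybenzyloxy)-2,6,10-trimethyl-5-(triethylsilyloxy)-9-[(triethylsilyloxy)methyl]undeca-2,6,10-triene
Conditions: (4-methoxybenzyloxy)trimethylsilane (2.5 equiv), Me3SiOTf (5 mol%), CH2Cl2, −78 °C; pyridine quench
Reagents that add atoms: (4-methoxybenzyloxy)trimethylsilane, COc1ccc(CO[Si](C)(C)C)cc1
Why: Noyori aprotic acetalisation converts the enal into its unsaturated acetal without double-bond migration and without loss of the silyl ethers; the 4-methoxybenzyl group is chosen so that the ether left on O9 after step 9 can be removed oxidatively.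

Step 8
Reactants: 12 (2E,5S,6Z,9R)-1,1-bis(4-methoxybenzyloxy)-2,6,10-trimethyl-5-(triethylsilyloxy)-9-[(triethylsilyloxy)methyl]undeca-2,6,10-triene
Product: 14 (2R,4Z,6S,8E)-10,10-bis(4-methoxybenzyloxy)-5,9-dimethyl-2-(prop-1-en-2-yl)-6-(triethylsilyloxy)deca-4,8-dienal, via alkoxysulfonium chloride 13 (not isolated)
Conditions: (COCl)2, DMSO, CH2Cl2, −78 to −40 °C; then Et3N, −78 to 0 °C
Reagents that add atoms: none
Why: Swern oxidation acts directly on the primary triethylsilyl ether and leaves the secondary one and the acetal intact, giving the C8 aldehyde under cold, briefly basic conditions that should not epimerise or conjugate the α-isopropenyl centre C7.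

Step 9
Reactants: 14 (2R,4Z,6S,8E)-10,10-bis(4-methoxybenzyloxy)-5,9-dimethyl-2-(prop-1-en-2-yl)-6-(triethylsilyloxy)deca-4,8-dienal
Product: 17 (3S,7R,8S,9R)-9-(4-methoxybenzyloxy)-3-(triethylsilyloxy)germacra-1(10)Z,4Z,11-trien-8-ol, via iodo ether 15 (not isolated), via allylchromium species 16 (not isolated)
Conditions: Me3SiI (1.2 equiv), THF, −78 °C; syringe-pump addition to CrCl2 (8 equiv), THF, −30 °C, 2 mM; aq. NaHCO3
Reagents that add atoms: none
Why: Proposed new method: a ten-membered-ring, intramolecular version of the Takai–Utimoto reaction, in which Me3SiI ionises the unsaturated acetal to iodo ether 15, two CrCl2 reduce it to the γ-alkoxyallylchromium 16 (chromium on C1, as these reagents react through the oxygen-bearing terminus), and the former carbonyl carbon C9 adds to the C8 aldehyde with allylic transposition; the closest known chemistry is the intermolecular anti(erythro)-selective γ-alkoxyallylchromium addition to aldehydes and Nozaki–Hiyama-type macrocyclisations, and by analogy the chromium-bridged cyclic transition state should give the 8,9-anti pair, Felkin–Anh attack anti to the C7 isopropenyl group the 7,8-anti pair, and the short C2–C7 tether should span that transition state only with C2 pseudo-axial, which makes the new C1=C10 olefin Z.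

Step 10
Reactants: 17 (3S,7R,8S,9R)-9-(4-methoxybenzyloxy)-3-(triethylsilyloxy)germacra-1(10)Z,4Z,11-trien-8-ol; 18 senecioic acid
Product: 20 (3S,7R,8S,9R)-9-(4-methoxybenzyloxy)-3-(triethylsilyloxy)germacra-1(10)Z,4Z,11-trien-8-yl senecioate, via mixed anhydride 19 (not isolated)
Conditions: 18, 2,4,6-trichlorobenzoyl chloride, Et3N, THF, rt; then 17, DMAP, toluene, rt
Reagents that add atoms: none
Why: Yamaguchi esterification of the only free hydroxyl (O8) with the unhindered carbonyl of the mixed anhydride; no stereocentre is affected.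

Step 11
Reactants: 20 (3S,7R,8S,9R)-9-(4-methoxybenzyloxy)-3-(triethylsilyloxy)germacra-1(10)Z,4Z,11-trien-8-yl senecioate
Product: 21 (3S,7R,8S,9R)-3-hydroxy-9-(4-methoxybenzyloxy)germacra-1(10)Z,4Z,11-trien-8-yl senecioate
Conditions: HF·pyridine, pyridine/THF, 0 °C
Reagents that add atoms: none
Why: Fluoride-mediated desilylation under buffered acidic conditions frees O3 without ester migration or loss of the benzyl-type ether.

Step 12
Reactants: 21 (3S,7R,8S,9R)-3-hydroxy-9-(4-methoxybenzyloxy)germacra-1(10)Z,4Z,11-trien-8-yl senecioate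
Product: 22 (3S,4R,5S,7R,8S,9R)-4,5-epoxy-3-hydroxy-9-(4-methoxybenzyloxy)germacra-1(10)Z,11-dien-8-yl senecioate
Conditions: mCPBA (1.05 equiv), NaHCO3, CH2Cl2, −20 to 0 °C
Reagents that add atoms: 3-chloroperbenzoic acid, O=C(OO)c1cccc(Cl)c1
Why: Hydroxyl-assisted peracid epoxidation (Henbest type): hydrogen bonding to the free O3 speeds attack on C4=C5 relative to the ether-flanked C1=C10 and the isopropenyl group, and for a Z-allylic alcohol under allylic 1,3-strain (as in medium-ring cycloalkenols) the oxirane forms anti (threo) to O3, which sets C4 and C5.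

Step 13
Reactants: 22 (3S,4R,5S,7R,8S,9R)-4,5-epoxy-3-hydroxy-9-(4-methoxybenzyloxy)germacra-1(10)Z,11-dien-8-yl senecioate; 23 angelic acid
Product: 25 (3S,4S,5S,7R,8S,9R)-3-angeloyloxy-4,5-epoxy-9-(4-methoxybenzyloxy)germacra-1(10)Z,11-dien-8-yl senecioate, via mixed anhydride 24 (not isolated)
Conditions: 23, 2,4,6-trichlorobenzoyl chloride, Et3N, toluene, rt, filter; then 22, toluene, 75 °C
Reagents that add atoms: none
Why: Yamaguchi-type mixed-anhydride angeloylation without a nucleophilic catalyst, the usual way to acylate a hindered alcohol with retention of the Z geometry of the angelate (the descriptor at C4 changes only because the priorities change).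

Step 14
Reactants: 25 (3S,4S,5S,7R,8S,9R)-3-angeloyloxy-4,5-epoxy-9-(4-methoxybenzyloxy)germacra-1(10)Z,11-dien-8-yl senecioate
Product: 26 (3S,4S,5S,7R,8S,9R)-3-angeloyloxy-4,5-epoxy-9-hydroxygermacra-1(10)Z,11-dien-8-yl senecioate
Conditions: DDQ, CH2Cl2/pH 7 buffer, 0 °C
Reagents that add atoms: none
Why: Oxidative cleavage of the 4-methoxybenzyl ether under neutral buffered conditions frees O9 without touching the esters, the oxirane or the olefins and without base-induced 8-to-9 acyl shift.

Step 15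
Reactants: 26 (3S,4S,5S,7R,8S,9R)-3-angeloyloxy-4,5-epoxy-9-hydroxygermacra-1(10)Z,11-dien-8-yl senecioate
Product: 27 (1R,3S,4S,5S,7R,8S,9S,10S)-3-angeloyloxy-1,10:4,5-diepoxy-9-hydroxygermacr-11-en-8-yl senecioate (CNP0320216.1)
Conditions: VO(acac)2 (5 mol%), t-BuOOH, CH2Cl2, 0 °C to rt
Reagents that add atoms: tert-butyl hydroperoxide, CC(C)(C)OO
Why: Vanadium-alkoxide-directed epoxidation (Sharpless–Michaelson): the C9 vanadate delivers oxygen to C1=C10 on the face of O9, the cis-epoxy-alcohol sense found for medium-ring cycloalkenols, which sets C1 and C10 while the isopropenyl group and the unsaturated esters are left alone.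

**Compound list**

1 | (S)-(+)-carvone | CC1=CC[C@@H](CC1=O)C(C)=C | starting material
2 | lithium (3S)-6-methyl-3-(prop-1-en-2-yl)cyclohexa-1,5-dien-1-olate (not isolated) | CC1=CC[C@@H](C=C1[O-])C(C)=C.[Li+] | intermediate
3 | (5R,6R)-6-hydroxy-2-methyl-5-(prop-1-en-2-yl)cyclohex-2-en-1-one | CC1=CC[C@@H]([C@@H](O)C1=O)C(C)=C | intermediate
4 | (1R,6R)-3-methyl-6-(prop-1-en-2-yl)cyclohex-3-ene-1,2-diol (both C2 epimers) | CC1=CC[C@@H]([C@@H](O)C1O)C(C)=C | intermediate
5 | (2Z,5R)-5-formyl-2,6-dimethylhepta-2,6-dienal (not isolated) | O=C/C(C)=C\C[C@@H](C=O)C(C)=C | intermediate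
6 | (2Z,5R)-5-(hydroxymethyl)-2,6-dimethylhepta-2,6-dienal | O=C/C(C)=C\C[C@@H](CO)C(C)=C | intermediate
7 | allylboronic acid pinacol ester | C=CCB1OC(C)(C)C(C)(C)O1 | starting material
8 | (2R,4Z,6S)-5-methyl-2-(prop-1-en-2-yl)nona-4,8-diene-1,6-diol | C=CC[C@H](O)/C(C)=C\C[C@@H](CO)C(C)=C | intermediate
9 | (4S,5Z,8R)-5,9-dimethyl-4-(triethylsilyloxy)-8-[(triethylsilyloxy)methyl]deca-1,5,9-triene | C=CC[C@H](O[Si](CC)(CC)CC)/C(C)=C\C[C@@H](CO[Si](CC)(CC)CC)C(C)=C | intermediate
10 | methacrolein | CC(=C)C=O | starting material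
11 | (2E,5S,6Z,9R)-2,6,10-trimethyl-5-(triethylsilyloxy)-9-[(triethylsilyloxy)methyl]undeca-2,6,10-trienal | O=C/C(C)=C/C[C@H](O[Si](CC)(CC)CC)/C(C)=C\C[C@@H](CO[Si](CC)(CC)CC)C(C)=C | intermediate
12 | bis(4-methoxybenzyl) acetal of 11 | COc1ccc(COC(OCc2ccc(OC)cc2)/C(C)=C/C[C@H](O[Si](CC)(CC)CC)/C(C)=C\C[C@@H](CO[Si](CC)(CC)CC)C(C)=C)cc1 | intermediate
13 | dimethyl(alkoxy)sulfonium chloride formed from 12 at the primary oxygen (not isolated) | COc1ccc(COC(OCc2ccc(OC)cc2)/C(C)=C/C[C@H](O[Si](CC)(CC)CC)/C(C)=C\C[C@@H](CO[S+](C)C)C(C)=C)cc1.[Cl-] | intermediate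
14 | (2R,4Z,6S,8E)-10,10-bis(4-methoxybenzyloxy)-5,9-dimethyl-2-(prop-1-en-2-yl)-6-(triethylsilyloxy)deca-4,8-dienal | COc1ccc(COC(OCc2ccc(OC)cc2)/C(C)=C/C[C@H](O[Si](CC)(CC)CC)/C(C)=C\C[C@@H](C=O)C(C)=C)cc1 | intermediate
15 | (2R,4Z,6S,8E)-10-iodo-10-(4-methoxybenzyloxy)-5,9-dimethyl-2-(prop-1-en-2-yl)-6-(triethylsilyloxy)deca-4,8-dienal, C10 epimers (not isolated) | COc1ccc(COC(I)/C(C)=C/C[C@H](O[Si](CC)(CC)CC)/C(C)=C\C[C@@H](C=O)C(C)=C)cc1 | intermediate
16 | γ-(4-methoxybenzyloxy)allylchromium dichloride, trivalent chromium on germacrane C1, enol ether C9=C10 (not isolated) | COc1ccc(CO/C=C(\C)C([Cr](Cl)Cl)C[C@H](O[Si](CC)(CC)CC)/C(C)=C\C[C@@H](C=O)C(C)=C)cc1 | intermediate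
17 | (3S,7R,8S,9R)-9-(4-methoxybenzyloxy)-3-(triethylsilyloxy)germacra-1(10)Z,4Z,11-trien-8-ol (isopropenyl, O8 and O9 on one ring face) | C=C(C)[C@H]1C/C=C(C)\[C@@H](O[Si](CC)(CC)CC)C/C=C(C)\[C@@H](OCc2ccc(OC)cc2)[C@H]1O | intermediate
18 | senecioic acid (3-methylbut-2-enoic acid) | CC(C)=CC(=O)O | starting material
19 | 3-methylbut-2-enoic 2,4,6-trichlorobenzoic anhydride (not isolated) | CC(C)=CC(=O)OC(=O)c1c(Cl)cc(Cl)cc1Cl | intermediate
20 | (3S,7R,8S,9R)-9-(4-methoxybenzyloxy)-3-(triethylsilyloxy)germacra-1(10)Z,4Z,11-trien-8-yl senecioate | C=C(C)[C@H]1C/C=C(C)\[C@@H](O[Si](CC)(CC)CC)C/C=C(C)\[C@@H](OCc2ccc(OC)cc2)[C@H]1OC(=O)C=C(C)C | intermediate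
21 | (3S,7R,8S,9R)-3-hydroxy-9-(4-methoxybenzyloxy)germacra-1(10)Z,4Z,11-trien-8-yl senecioate | C=C(C)[C@H]1C/C=C(C)\[C@@H](O)C/C=C(C)\[C@@H](OCc2ccc(OC)cc2)[C@H]1OC(=O)C=C(C)C | intermediate
22 | (3S,4R,5S,7R,8S,9R)-4,5-epoxy-3-hydroxy-9-(4-methoxybenzyloxy)germacra-1(10)Z,11-dien-8-yl senecioate (oxirane anti to O3) | C=C(C)[C@H]1C[C@@H]2O[C@]2(C)[C@@H](O)C/C=C(C)\[C@@H](OCc3ccc(OC)cc3)[C@H]1OC(=O)C=C(C)C | intermediate
23 | angelic acid ((Z)-2-methylbut-2-enoic acid) | C/C=C(/C)C(=O)O | starting material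
24 | (Z)-2-methylbut-2-enoic 2,4,6-trichlorobenzoic anhydride (not isolated) | C/C=C(/C)C(=O)OC(=O)c1c(Cl)cc(Cl)cc1Cl | intermediate
25 | (3S,4S,5S,7R,8S,9R)-3-angeloyloxy-4,5-epoxy-9-(4-methoxybenzyloxy)germacra-1(10)Z,11-dien-8-yl senecioate | C=C(C)[C@H]1C[C@@H]2O[C@]2(C)[C@@H](OC(=O)/C(C)=C\C)C/C=C(C)\[C@@H](OCc3ccc(OC)cc3)[C@H]1OC(=O)C=C(C)C | intermediate
26 | (3S,4S,5S,7R,8S,9R)-3-angeloyloxy-4,5-epoxy-9-hydroxygermacra-1(10)Z,11-dien-8-yl senecioate | C=C(C)[C@H]1C[C@@H]2O[C@]2(C)[C@@H](OC(=O)/C(C)=C\C)C/C=C(C)\[C@@H](O)[C@H]1OC(=O)C=C(C)C | intermediate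
27 | (1R,3S,4S,5S,7R,8S,9S,10S)-3-angeloyloxy-1,10:4,5-diepoxy-9-hydroxygermacr-11-en-8-yl senecioate (CNP0320216.1) | C=C(C)[C@H]1C[C@@H]2O[C@]2(C)[C@@H](OC(=O)/C(C)=C\C)C[C@H]2O[C@@]2(C)[C@@H](O)[C@H]1OC(=O)C=C(C)C | target

**Totals**

Total steps: 15. Longest linear sequence: 15 steps (from 1; compounds 7, 10, 18 and 23 enter as bought).

**Three steps most likely to fail, each with a fallback**

Step 9, the ring closure. The chromium allyl is fluxional, so it could close through C1 to an eight-membered ring, give the other C8/C9 pairing or an E olefin, or oligomerise. The fallback makes the same C8–C9 bond from a regiodefined tin/indium reagent. It sets out from enal 11: Bu3SnLi (THF, −78 °C) adds 1,2 and the stannyl alkoxide is capped with 4-methoxybenzyl bromide/Bu4NI to give the α-(4-methoxybenzyloxy)allylstannane F1. Swern oxidation of its primary silyl ether gives the stannyl aldehyde F2. InCl3 (EtOAc, −78 °C to rt, 1 mM) then transmetalates by anti-SE2′ to the C1-indium species, which adds through C9 in a cyclic transition state (Marshall-type anti-selective addition) and comes back to the route at macrocycle 17.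

Step 13, the angeloylation. The hindered epoxy alcohol may acylate slowly, the ester may leak to the tiglate, or the oxirane may open at 75 °C. The fallback builds the angelate on the substrate instead. It sets out from 22: esterification with 2-[bis(2,2,2-trifluoroethoxy)phosphoryl]propanoic acid (DCC, DMAP, CH2Cl2, rt) gives the phosphonopropionate F3. KN(SiMe3)2/18-crown-6 (THF, −78 °C) followed by acetaldehyde (Still–Gennari olefination) forms the Z-2-methylbut-2-enoate and comes back at 25.

Step 3, the selective reduction. Over-reduction of the enal or Z-to-E drift of the dialdehyde would lose material. The fallback sets out from diol 4: NaIO4 as before, then excess NaBH4 (MeOH, 0 °C) reduces both aldehydes of 5 to (2R,4Z)-5-methyl-2-(prop-1-en-2-yl)hex-4-ene-1,6-diol F4. MnO2 (CH2Cl2, rt) then oxidises only the allylic primary alcohol and comes back at 6.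

Further compounds
F1 | step 9 | tributyl{(2E,5S,6Z,9R)-1-(4-methoxybenzyloxy)-2,6,10-trimethyl-5-(triethylsilyloxy)-9-[(triethylsilyloxy)methyl]undeca-2,6,10-trien-1-yl}stannane (C1 epimers) | CCCC[Sn](CCCC)(CCCC)C(OCc1ccc(OC)cc1)/C(C)=C/C[C@H](O[Si](CC)(CC)CC)/C(C)=C\C[C@@H](CO[Si](CC)(CC)CC)C(C)=C
F2 | step 9 | (2R,4Z,6S,8E)-10-(4-methoxybenzyloxy)-5,9-dimethyl-2-(prop-1-en-2-yl)-10-(tributylstannyl)-6-(triethylsilyloxy)deca-4,8-dienal (C10 epimers) | CCCC[Sn](CCCC)(CCCC)C(OCc1ccc(OC)cc1)/C(C)=C/C[C@H](O[Si](CC)(CC)CC)/C(C)=C\C[C@@H](C=O)C(C)=C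
F3 | step 13 | (3S,4S,5S,7R,8S,9R)-3-{2-[bis(2,2,2-trifluoroethoxy)phosphoryl]propanoyloxy}-4,5-epoxy-9-(4-methoxybenzyloxy)germacra-1(10)Z,11-dien-8-yl senecioate | C=C(C)[C@H]1C[C@@H]2O[C@]2(C)[C@@H](OC(=O)C(C)P(=O)(OCC(F)(F)F)OCC(F)(F)F)C/C=C(C)\[C@@H](OCc3ccc(OC)cc3)[C@H]1OC(=O)C=C(C)C
F4 | step 3 | (2R,4Z)-5-methyl-2-(prop-1-en-2-yl)hex-4-ene-1,6-diol | OC/C(C)=C\C[C@@H](CO)C(C)=C
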